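## The problem

Compound 44 is a germacranolide whose ten-membered carbocycle (C1–C10) is bridged twice. An oxygen joins C3 to the quaternary C10, so that O, C10, C1, C2 and C3 form a 3(2H)-furanone, and C6/C7 carry a trans-fused α-methylene-γ-butyrolactone. Five contiguous stereocentres (6R,7S,8S,9S,10S) lie on the C6–C10 arc. The C7 branch and the C8, C9 and C10 oxygens all sit on one ring face, only the C6 oxygen sits on the other, and the C4=C5 alkene between the two bridges is Z. C10 is a fully substituted carbinol that no later step can correct, so it must be set early by a reagent and then relay its configuration to C9, C8 and C7. C6 can be set last, from a ketone. The cis C8/C9 diol carries two different acyl groups, so the two oxygens have to be told apart long before acylation. The exo-methylene lactone, the cross-conjugated furanone and the two esters will not survive strong base, hydride or nucleophiles and belong at the end. The enabling feature is that C6 bears oxygen while C2–C3 is at the oxidation level of an alkyne: a C6 ketone and a C2≡C3 alkyne are what an α,β-epoxy ketone fragmentation leaves, so the ten-membered ring can be unfolded from a five–seven bicycle in which C2 and C6 are bonded.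

## Retrosynthesis

**Esters and furanone (44 → 38).** The C8 methacrylate is cut first (43), then the C3–O bond of the furanone (ynone 42), then the C1 carbonyl (41), the silyl ethers (40) and the C9 acetate (39, 38). Closing the furanone from an α′-hydroxy ynone is a 5-endo-dig addition that needs no oxidation-state change. The order is fixed by regiochemistry: C9 is acetylated while C10–OH is tertiary and C8/C1 are silylated, and the C1 ketone is only unveiled afterwards, so C9–OH can never compete for the ynone. Keeping C9/C10 as one acetonide and C8 as a silyl ether from the start removes the need for a selective acylation of a cis-diol.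

**Lactone (38 → 33).** The exocyclic C11=C13 bond is cut back to lactone 35 (Mannich methylenation), and the C12–O bond to diol 33 (oxidative lactonisation). The side chain is therefore carried as a saturated 2-oxyethyl group. This keeps C7–H from being doubly activated next to the later C6 ketone and leaves no pendant alkene to trap cations in the five-ring annulation. The price is one extra step for C13.

**C6 carbinol (33 → 29).** The C6–H bond is cut back to enynone 29. Hydride should enter from the open face and give the (6S)-alcohol 30, the wrong epimer for a trans lactone. The same open face then serves an SN2 inversion (ester 31, then 32), so the sequence needs no control element that the ring does not already offer.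

**C4=C5 alkene (29 → 27).** The alkene is removed to give cyclodecynone 27. With only one ketone present and a non-allylic C7–H, kinetic enolisation towards the C5 methylene decides the regiochemistry, and the ring enforces the Z geometry.

**Ten-membered ring (27 → 25).** C2 and C6 are reconnected: 27 is the fragmentation product of the ring-fusion epoxy ketone 25. Against direct closures of the ten-membered ring at C9–C10, C8–C9 or C5–C6, this cut forms no σ bond and no stereocentre in the medium ring, and it delivers the alkyne and the C6 ketone exactly where the furanone and lactone need them. The forward step only has to fragment faster than the epoxide opens.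

**Five-membered ring (25 → 23).** The epoxide comes from enone 24 by nucleophilic epoxidation. The C5–C6 bond of 24 is cut to the cross-conjugated dienone 23 (Nazarov cyclisation), the classical partner of the fragmentation. The forward reaction must tolerate silyl ethers, an acetonide and a PMB ether.

**Seven-membered ring (23 → 15).** The C3–C4 bond is cut to ester 20 and isopropenylmagnesium bromide 21, the C2=C6 alkene to diene 18 (ring-closing metathesis via 19), and the C1–C2 bond to aldehyde 15 and methyl propiolate 16. Closing at C2=C6 puts the acyl handle on C2 directly. Closing at C8=C9 or C9=C10 would demand a dihydroxylation on the more hindered face. C1 needs no control because it ends as a ketone.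

**C7–C8 bond (15 → 11 + 4).** Aldehyde 15 comes from alcohol 12 (via 13 and 14), and 12 is cut into aldehyde 11 and allylic bromide 4. A chromium-mediated allylation sets C7 and C8 together, anti to each other and Felkin–Anh to C9, which is the all-cis array required. An auxiliary aldol would need several more steps to turn the acyl group into the side chain.

**C9/C10 (11 → 5 + 6).** Aldehyde 11 is traced through acetonide 10 and benzoate 9 to epoxy alcohol 8, the product of a Sharpless kinetic resolution of dienol 7, itself made from methacrolein 5 and vinylmagnesium bromide 6. The epoxidation fixes the quaternary C10 and, by matching, C9, and the erythro relationship it gives is the one needed.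

**Allylic bromide (4 → 1).** Bromide 4 comes from PMB ether 2 and dibromide 3 by cross-metathesis; 2 comes from but-3-en-1-ol 1.

## Roads not taken

**Alternative 1:** The C9–C10 bond is cut. In the forward sense the C9 aldehyde of the open-chain silyloxyfuran A1 is activated by BF3·OEt2 and attacked by the furan carbon that becomes C10, which closes the ten-membered ring, restores the furanone and gives the 9-deacetyl compound A2. This is the most convergent of all the plans: ring, furanone, C9 and C10 arise in one late step and only an acetylation remains, so it would be roughly ten steps shorter than the chosen route. Its weak points are stereochemical and chemical. A quaternary C10 and the C9 carbinol must both form with the right sense inside a ten-membered transition state that contains a Z-alkene and a trans lactone and offers no obvious control element. The aldehyde of A1 is α-acyloxy and adjacent to C7, so elimination and epimerisation compete under Lewis acid. Oligomerisation is a further risk. Against its brevity the chosen plan sets that C10 and C9 are fixed by a reagent-controlled epoxidation at the second step and that the ring-forming event creates no stereocentre.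

**Alternative 2:** The C2–C3 and C4–C5 bonds are cut. In the forward sense the prop-1-ynyl ether on the C10 oxygen of cyclooctenone A3 adds across the C2=C5 enone alkene, and the four-membered ring so formed opens by cleavage of the old C2–C5 bond to give the furanone-bridged ten-membered ring A4. Like the chosen plan it avoids a direct medium-ring closure by breaking a bond shared by two smaller rings. It is better in one respect: furanone and C4=C5 alkene appear together, whereas the chosen route spends steps 19 and 28–30 on them. Its weaknesses are precedent and geometry. Cycloadditions of simple ynol ethers to enones through a one-atom oxygen tether are thinly documented. The ring opening must break one specific bond of a fused cyclobutene and deliver a Z alkene, whereas a thermal conrotatory opening tends to place a trans alkene in the new ring. The eight-membered precursor A3 carries the same four stereocentres as cycloheptene 20 and is no easier to make. The chosen plan answers with a fragmentation of a well-known type whose alkene geometry is set separately by the ring.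

**Alternative 3:** The C8–C9 bond is cut. In the forward sense SmI2 reduces both aldehydes of the enyne dialdehyde A5 to ketyls that couple, closing the ring as the cis 8,9-diol A6 with lactone and Z-enyne already in place. The plan is convergent and shorter, and the pinacol coupling does give cis diols in medium rings. For this target it has three problems. SmI2 also reduces α-methylene lactones and can engage the conjugated enyne. The C8 aldehyde is α to C7 and epimerisable, and which face the cis diol takes relative to C7 and C10 is open. The product A6 is a free cis diol that must then be acylated with two different acids at C8 and C9, which is exactly the regiochemical problem the chosen plan removes by protecting C9/C10 and C8 differently from step 6 on. The chosen route pays for this with length.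

Key step: step 18

Assumption: locants C1–C15 are those of the germacrane skeleton of 44 and are kept for all intermediates; α denotes the ring face of the C10 oxygen and β the opposite face; the configurations drawn at C1 (step 12), C4 (step 16) and the 2,6-epoxide (step 17) are the expected major ones and are all erased in steps 18, 19 and 29, so minor isomers converge.

## Steps

Step 1
Reactants: 1 but-3-en-1-ol
Product: 2 1-[(but-3-en-1-yloxy)methyl]-4-methoxybenzene
Conditions: NaH, PMBCl, Bu4NI (cat.), THF, 0 °C to rt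
Reagents that add atoms: 4-methoxybenzyl chloride, COc1ccc(CCl)cc1
Why: Williamson etherification of a primary alkoxide with a benzylic chloride; the PMB ether is the one group that can later be removed oxidatively beside silyl ethers and an acetonide.

Step 2
Reactants: 2 1-[(but-3-en-1-yloxy)methyl]-4-methoxybenzene; 3 (E)-1,4-dibromobut-2-ene
Product: 4 1-({[(3E)-5-bromopent-3-en-1-yl]oxy}methyl)-4-methoxybenzene
Conditions: second-generation Hoveyda–Grubbs catalyst (3 mol%), 3 (3 equiv), CH2Cl2, 40 °C
Reagents that add atoms: none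
Why: Olefin cross-metathesis of a terminal alkene with an excess of a symmetrical allylic dibromide should give the E allylic bromide; the E/Z ratio is immaterial because both isomers converge in step 8.

Step 3
Reactants: 5 methacrolein; 6 vinylmagnesium bromide
Product: 7 rac-2-methylpenta-1,4-dien-3-ol
Conditions: THF, −78 to 0 °C; aq. NH4Cl
Reagents that add atoms: none
Why: Grignard 1,2-addition to an enal gives the racemic bis-allylic alcohol that carries C8, C9, C10, C1 and the C14 methyl.

Step 4
Reactants: 7 rac-2-methylpenta-1,4-dien-3-ol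
Product: 8 (S)-1-[(R)-2-methyloxiran-2-yl]prop-2-en-1-ol
Conditions: Ti(OiPr)4 (10 mol%), L-(+)-diisopropyl tartrate (15 mol%), t-BuOOH (0.45 equiv), 4 Å sieves, CH2Cl2, −20 °C
Reagents that add atoms: tert-butyl hydroperoxide, CC(C)(C)OO
Why: Sharpless kinetic resolution: with the L-(+)-tartrate only the (S)-alcohol is epoxidised quickly, at the more nucleophilic 1,1-disubstituted alkene and anti to the carbinol substituent (erythro), which sets C9 (S) and the quaternary C10 (R) in the relationship that becomes the cis 9,10-diol; unreacted (R)-7 is separated.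

Step 5
Reactants: 8 (S)-1-[(R)-2-methyloxiran-2-yl]prop-2-en-1-ol
Product: 9 (2R,3S)-2,3-dihydroxy-2-methylpent-4-en-1-yl benzoate
Conditions: Ti(OiPr)4 (1.5 equiv), PhCO2H, CH2Cl2, rt
Reagents that add atoms: benzoic acid, OC(=O)c1ccccc1
Why: Ti(OiPr)4-assisted opening of a 2,3-epoxy alcohol at the carbon remote from the carbinol, here the unsubstituted CH2 (C1), so neither stereocentre is touched and C1 arrives protected.

Step 6
Reactants: 9 (2R,3S)-2,3-dihydroxy-2-methylpent-4-en-1-yl benzoate
Product: 10 [(4R,5S)-5-ethenyl-2,2,4-trimethyl-1,3-dioxolan-4-yl]methyl benzoate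
Conditions: Me2C(OMe)2, PPTS, CH2Cl2, rt
Reagents that add atoms: 2,2-dimethoxypropane, COC(C)(C)OC
Why: Acid-catalysed transketalisation of the only 1,2-diol; the acetonide ties the C9 and C10 oxygens together and leaves C8 to be protected on its own.

Step 7
Reactants: 10 [(4R,5S)-5-ethenyl-2,2,4-trimethyl-1,3-dioxolan-4-yl]methyl benzoate
Product: 11 [(4R,5R)-5-formyl-2,2,4-trimethyl-1,3-dioxolan-4-yl]methyl benzoate
Conditions: O3, CH2Cl2, −78 °C; then PPh3
Reagents that add atoms: ozone, [O-][O+]=O
Why: Ozonolysis with reductive work-up turns the vinyl group into the C8 aldehyde under neutral conditions, so the α-alkoxy centre C9 does not epimerise.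

Step 8
Reactants: 11 [(4R,5R)-5-formyl-2,2,4-trimethyl-1,3-dioxolan-4-yl]methyl benzoate; 4 1-({[(3E)-5-bromopent-3-en-1-yl]oxy}methyl)-4-methoxybenzene
Product: 12 [(4R,5S)-5-{(1S,2S)-1-hydroxy-2-[2-(4-methoxybenzyloxy)ethyl]but-3-en-1-yl}-2,2,4-trimethyl-1,3-dioxolan-4-yl]methyl benzoate
Conditions: CrCl2 (4 equiv), THF, 0 °C to rt
Reagents that add atoms: none
Why: Nozaki–Hiyama allylation: the γ-substituted allylchromium reagent adds through its γ-carbon in a chair transition state, giving the anti relationship of C7 and C8 whatever the bromide geometry, and it attacks the aldehyde anti to the C9–O bond (Felkin–Anh), so C7 (S) and C8 (S) are both set from C9.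

Step 9
Reactants: 12 [(4R,5S)-5-{(1S,2S)-1-hydroxy-2-[2-(4-methoxybenzyloxy)ethyl]but-3-en-1-yl}-2,2,4-trimethyl-1,3-dioxolan-4-yl]methyl benzoate
Product: 13 [(4R,5S)-5-{(1S,2S)-1-(tert-butyldimethylsilyloxy)-2-[2-(4-methoxybenzyloxy)ethyl]but-3-en-1-yl}-2,2,4-trimethyl-1,3-dioxolan-4-yl]methyl benzoate
Conditions: TBSOTf, 2,6-lutidine, CH2Cl2, −40 to 0 °C
Reagents that add atoms: tert-butyldimethylsilyl triflate, CC(C)(C)[Si](C)(C)OS(=O)(=O)C(F)(F)F
Why: Silylation of the hindered secondary C8 alcohol with the silyl triflate; C8 now carries a group different from the C9/C10 acetonide.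

Step 10
Reactants: 13 [(4R,5S)-5-{(1S,2S)-1-(tert-butyldimethylsilyloxy)-2-[2-(4-methoxybenzyloxy)ethyl]but-3-en-1-yl}-2,2,4-trimethyl-1,3-dioxolan-4-yl]methyl benzoate
Product: 14 [(4R,5S)-5-{(1S,2S)-1-(tert-butyldimethylsilyloxy)-2-[2-(4-methoxybenzyloxy)ethyl]but-3-en-1-yl}-2,2,4-trimethyl-1,3-dioxolan-4-yl]methanol
Conditions: K2CO3, MeOH, rt
Reagents that add atoms: none
Why: Base-catalysed methanolysis removes the primary benzoate; the secondary silyl ether, acetonide and PMB ether are inert.

Step 11
Reactants: 14 [(4R,5S)-5-{(1S,2S)-1-(tert-butyldimethylsilyloxy)-2-[2-(4-methoxybenzyloxy)ethyl]but-3-en-1-yl}-2,2,4-trimethyl-1,3-dioxolan-4-yl]methanol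
Product: 15 (4S,5S)-5-{(1S,2S)-1-(tert-butyldimethylsilyloxy)-2-[2-(4-methoxybenzyloxy)ethyl]but-3-en-1-yl}-2,2,4-trimethyl-1,3-dioxolane-4-carbaldehyde
Conditions: Dess–Martin periodinane, NaHCO3, CH2Cl2, rt
Reagents that add atoms: none
Why: Dess–Martin oxidation of a neopentyl-type primary alcohol to the C1 aldehyde, which has no α-hydrogen and cannot epimerise.

Step 12
Reactants: 15 (4S,5S)-5-{(1S,2S)-1-(tert-butyldimethylsilyloxy)-2-[2-(4-methoxybenzyloxy)ethyl]but-3-en-1-yl}-2,2,4-trimethyl-1,3-dioxolane-4-carbaldehyde; 16 methyl propiolate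
Product: 18 methyl 2-{(R)-hydroxy[(4R,5S)-5-{(1S,2S)-1-(tert-butyldimethylsilyloxy)-2-[2-(4-methoxybenzyloxy)ethyl]but-3-en-1-yl}-2,2,4-trimethyl-1,3-dioxolan-4-yl]methyl}prop-2-enoate, via methyl 2-(diisobutylalumanyl)prop-2-enoate 17 (not isolated)
Conditions: i-Bu2AlH, NMO, THF, 0 °C, then 16; then 15, 0 °C to rt
Reagents that add atoms: none
Why: Hydroalumination of the propiolate gives the α-aluminoacrylate 17, which adds to the hindered aldehyde to give the Morita–Baylis–Hillman-type adduct (vinylalumination), useful where the amine-catalysed reaction fails with α-quaternary aldehydes; the Felkin–Anh (R) carbinol is expected at C1, but either epimer serves.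

Step 13
Reactants: 18 methyl 2-{(R)-hydroxy[(4R,5S)-5-{(1S,2S)-1-(tert-butyldimethylsilyloxy)-2-[2-(4-methoxybenzyloxy)ethyl]but-3-en-1-yl}-2,2,4-trimethyl-1,3-dioxolan-4-yl]methyl}prop-2-enoate
Product: 19 methyl 1α-hydroxy-9α,10α-(isopropylidenedioxy)-10β-methyl-7α-[2-(4-methoxybenzyloxy)ethyl]-8α-(tert-butyldimethylsilyloxy)cyclohept-2(6)-ene-2-carboxylate (ring C1–C2–C6–C7–C8–C9–C10)
Conditions: second-generation Hoveyda–Grubbs catalyst (10 mol%), toluene (2 mM), 80 °C
Reagents that add atoms: none
Why: Ring-closing metathesis of the terminal vinyl group onto the 2-substituted acrylate closes the seven-membered ring as the trisubstituted enoate; the cis-acetonide holds the two chain ends together.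

Step 14
Reactants: 19 methyl 1α-hydroxy-9α,10α-(isopropylidenedioxy)-10β-methyl-7α-[2-(4-methoxybenzyloxy)ethyl]-8α-(tert-butyldimethylsilyloxy)cyclohept-2(6)-ene-2-carboxylate
Product: 20 methyl 1α,8α-bis(tert-butyldimethylsilyloxy)-9α,10α-(isopropylidenedioxy)-10β-methyl-7α-[2-(4-methoxybenzyloxy)ethyl]cyclohept-2(6)-ene-2-carboxylate
Conditions: TBSOTf, 2,6-lutidine, CH2Cl2, 0 °C
Reagents that add atoms: tert-butyldimethylsilyl triflate, CC(C)(C)[Si](C)(C)OS(=O)(=O)C(F)(F)F
Why: Silylation of the allylic C1 alcohol; C1 and C8 now carry the same fluoride-labile group, to be removed together in step 28.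

Step 15
Reactants: 20 methyl 1α,8α-bis(tert-butyldimethylsilyloxy)-9α,10α-(isopropylidenedioxy)-10β-methyl-7α-[2-(4-methoxybenzyloxy)ethyl]cyclohept-2(6)-ene-2-carboxylate; 21 isopropenylmagnesium bromide
Product: 23 1-[1α,8α-bis(tert-butyldimethylsilyloxy)-9α,10α-(isopropylidenedioxy)-10β-methyl-7α-[2-(4-methoxybenzyloxy)ethyl]cyclohept-2(6)-en-2-yl]-2-methylprop-2-en-1-one, via N-methoxy-N-methylamide 22 (not isolated)
Conditions: MeNHOMe·HCl, i-PrMgCl, THF, −20 °C; then 21, −20 to 0 °C; aq. NH4Cl
Reagents that add atoms: N,O-dimethylhydroxylamine hydrochloride, CNOC.Cl (its atoms are in 22 only)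
Why: The magnesium amide converts the ester into the Weinreb amide 22, whose chelated tetrahedral adduct with the alkenyl Grignard reagent stops at the ketone stage, giving the cross-conjugated divinyl ketone.

Step 16
Reactants: 23 1-[1α,8α-bis(tert-butyldimethylsilyloxy)-9α,10α-(isopropylidenedioxy)-10β-methyl-7α-[2-(4-methoxybenzyloxy)ethyl]cyclohept-2(6)-en-2-yl]-2-methylprop-2-en-1-one
Product: 24 1α,8α-bis(tert-butyldimethylsilyloxy)-9α,10α-(isopropylidenedioxy)-4α,10β-dimethyl-7α-[2-(4-methoxybenzyloxy)ethyl]bicyclo[5.3.0]dec-2(6)-en-3-one (five-membered ring C2–C3–C4–C5–C6)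
Conditions: BF3·OEt2 (1.2 equiv), CH2Cl2, −40 to 0 °C
Reagents that add atoms: none
Why: Nazarov cyclisation: the Lewis acid generates the pentadienyl cation, conrotatory 4π closure forms C5–C6, and loss of H6 followed by protonation at C4 gives the ring-fusion enone; both vinyl groups are α-substituted, which favours closure, and the C4 methyl configuration is uncontrolled and irrelevant.

Step 17
Reactants: 24 1α,8α-bis(tert-butyldimethylsilyloxy)-9α,10α-(isopropylidenedioxy)-4α,10β-dimethyl-7α-[2-(4-methoxybenzyloxy)ethyl]bicyclo[5.3.0]dec-2(6)-en-3-one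
Product: 25 2β,6β-epoxy-1α,8α-bis(tert-butyldimethylsilyloxy)-9α,10α-(isopropylidenedioxy)-4α,10β-dimethyl-7α-[2-(4-methoxybenzyloxy)ethyl]bicyclo[5.3.0]decan-3-one
Conditions: 30% H2O2, NaOH, MeOH, 0 °C to rt
Reagents that add atoms: hydrogen peroxide, OO
Why: Weitz–Scheffer epoxidation of the tetrasubstituted enone; hydroperoxide should add to C6 from the β face, away from the α substituents on C1 and C7, and the epoxide face does not matter later.

Step 18
Reactants: 25 2β,6β-epoxy-1α,8α-bis(tert-butyldimethylsilyloxy)-9α,10α-(isopropylidenedioxy)-4α,10β-dimethyl-7α-[2-(4-methoxybenzyloxy)ethyl]bicyclo[5.3.0]decan-3-one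
Product: 27 1α,8α-bis(tert-butyldimethylsilyloxy)-9α,10α-(isopropylidenedioxy)-4α,10β-dimethyl-7α-[2-(4-methoxybenzyloxy)ethyl]cyclodec-2-yn-6-one, via tosylhydrazone 26 (not isolated)
Conditions: TsNHNH2, AcOH/CH2Cl2 (1:1), −20 °C to rt
Reagents that add atoms: p-toluenesulfonyl hydrazide, Cc1ccc(cc1)S(=O)(=O)NN (its atoms are in 26 only)
Why: Condensation at C3 gives tosylhydrazone 26; its nitrogen lone pair pushes electrons through C3 to C2 and opens the epoxide at C2, leaving an oxygen on C6 and an alkenyl diazene, and collapse of the C6–O to a carbonyl then breaks the C2–C6 bond while N2 and p-toluenesulfinate leave and the C2≡C3 alkyne forms (Eschenmoser–Tanabe fragmentation). The closest known reaction type is the fragmentation of ring-fusion epoxides of bicyclic α-methylcyclopentenones to 3-methylcycloalk-4-ynones, used for macrocyclic musk ketones, and of decalone epoxides to cyclodec-5-ynone. The ten-membered ring is not closed by bond formation but set free by ring expansion: the bond shared by the five- and seven-membered rings is cut, so no entropic or transannular cost of a direct closure arises, and a cyclodecyne is an isolable ring size. No stereocentre is made; C2 and C6 lose their configuration, C4 stays as a methine of no consequence, and C1 and C7–C10 are spectators. The selectivity needed is fragmentation ahead of simple acid-promoted epoxide opening; in the alkenyl diazene the ring holds the C2–C6 bond trans, that is anti-periplanar, to the C3–N bond, the ideal geometry for the cleavage. The weakly acidic, cold medium spares the silyl ethers, the acetonide and the PMB ether and does not epimerise C7, which becomes α to the new ketone only at the end.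

Step 19
Reactants: 27 1α,8α-bis(tert-butyldimethylsilyloxy)-9α,10α-(isopropylidenedioxy)-4α,10β-dimethyl-7α-[2-(4-methoxybenzyloxy)ethyl]cyclodec-2-yn-6-one
Product: 29 (4Z)-1α,8α-bis(tert-butyldimethylsilyloxy)-9α,10α-(isopropylidenedioxy)-4,10β-dimethyl-7α-[2-(4-methoxybenzyloxy)ethyl]cyclodec-4-en-2-yn-6-one, via trimethylsilyl enol ether 28 (not isolated)
Conditions: LiN(SiMe3)2, Me3SiCl, THF, −78 °C; then Pd(OAc)2, MeCN, rt
Reagents that add atoms: chlorotrimethylsilane, C[Si](C)(C)Cl (its atoms are in 28 only)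
Why: Kinetic deprotonation takes the unhindered C5 methylene and not the tertiary, non-allylic C7–H; Saegusa–Ito oxidation of the silyl enol ether (palladium enolate, β-hydride elimination of the propargylic C4–H) then gives the enynone, and the ring allows only the Z alkene.

Step 20
Reactants: 29 (4Z)-1α,8α-bis(tert-butyldimethylsilyloxy)-9α,10α-(isopropylidenedioxy)-4,10β-dimethyl-7α-[2-(4-methoxybenzyloxy)ethyl]cyclodec-4-en-2-yn-6-one
Product: 30 (4Z,6S)-1α,8α-bis(tert-butyldimethylsilyloxy)-9α,10α-(isopropylidenedioxy)-4,10β-dimethyl-7α-[2-(4-methoxybenzyloxy)ethyl]cyclodec-4-en-2-yn-6α-ol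
Conditions: NaBH4, CeCl3·7H2O, MeOH, −78 °C
Reagents that add atoms: none
Why: Luche 1,2-reduction of the enone; with the C7 side chain lying outward and the C7–C8 ring bond perpendicular to the planar enynone, hydride should enter anti to that ring bond past H7 (Felkin–Anh), which puts the new hydroxyl cis to the side chain (6S), the epimer of what the lactone needs.

Step 21
Reactants: 30 (4Z,6S)-1α,8α-bis(tert-butyldimethylsilyloxy)-9α,10α-(isopropylidenedioxy)-4,10β-dimethyl-7α-[2-(4-methoxybenzyloxy)ethyl]cyclodec-4-en-2-yn-6α-ol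
Product: 31 (4Z,6R)-1α,8α-bis(tert-butyldimethylsilyloxy)-9α,10α-(isopropylidenedioxy)-4,10β-dimethyl-7α-[2-(4-methoxybenzyloxy)ethyl]cyclodec-4-en-2-yn-6β-yl 4-nitrobenzoate
Conditions: 4-nitrobenzoic acid, PPh3, DIAD, toluene, 0 °C to rt
Reagents that add atoms: 4-nitrobenzoic acid, OC(=O)c1ccc(cc1)[N+](=O)[O-]
Why: Mitsunobu esterification inverts C6 by SN2 displacement of the oxyphosphonium group; the carboxylate comes in from the same open face that the hydride used, and attack at the tertiary C4 (SN2′) is disfavoured.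

Step 22
Reactants: 31 (4Z,6R)-1α,8α-bis(tert-butyldimethylsilyloxy)-9α,10α-(isopropylidenedioxy)-4,10β-dimethyl-7α-[2-(4-methoxybenzyloxy)ethyl]cyclodec-4-en-2-yn-6β-yl 4-nitrobenzoate
Product: 32 (4Z,6R)-1α,8α-bis(tert-butyldimethylsilyloxy)-7α-(2-hydroxyethyl)-9α,10α-(isopropylidenedioxy)-4,10β-dimethylcyclodec-4-en-2-yn-6β-yl 4-nitrobenzoate
Conditions: DDQ, CH2Cl2/pH 7 buffer, 0 °C
Reagents that add atoms: none
Why: Oxidative cleavage of the PMB ether; it is done while C6 is still esterified, so the activated allylic C6 carbinol cannot be oxidised by DDQ.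

Step 23
Reactants: 32 (4Z,6R)-1α,8α-bis(tert-butyldimethylsilyloxy)-7α-(2-hydroxyethyl)-9α,10α-(isopropylidenedioxy)-4,10β-dimethylcyclodec-4-en-2-yn-6β-yl 4-nitrobenzoate
Product: 33 (4Z,6R)-1α,8α-bis(tert-butyldimethylsilyloxy)-7α-(2-hydroxyethyl)-9α,10α-(isopropylidenedioxy)-4,10β-dimethylcyclodec-4-en-2-yn-6β-ol
Conditions: K2CO3, MeOH, 0 °C to rt
Reagents that add atoms: none
Why: Methanolysis of the activated 4-nitrobenzoate frees the (6R)-alcohol; no base-sensitive group is present yet.

Step 24
Reactants: 33 (4Z,6R)-1α,8α-bis(tert-butyldimethylsilyloxy)-7α-(2-hydroxyethyl)-9α,10α-(isopropylidenedioxy)-4,10β-dimethylcyclodec-4-en-2-yn-6β-ol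
Product: 35 (4Z)-1α,8α-bis(tert-butyldimethylsilyloxy)-9α,10α-(isopropylidenedioxy)-4,10β-dimethylcyclodec-4-en-2-yne fused at C6/C7 to a trans γ-butyrolactone (O on C6β, C11H2 on C7α, C12=O), via lactol 34 (not isolated)
Conditions: TEMPO (20 mol%), PhI(OAc)2, CH2Cl2, rt
Reagents that add atoms: none
Why: The oxoammonium oxidant takes the primary alcohol to the aldehyde, the C6 hydroxyl traps it as the five-membered lactol 34, and a second oxidation gives the lactone (oxidative lactonisation of a 1,4-diol) with retention at C6; C8 is silylated, so only the 6,12-lactone can form.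

Step 25
Reactants: 35 trans-fused γ-butyrolactone of step 24
Product: 38 the corresponding α-methylene lactone (C11=C13H2), other groups as in 35, via Mannich base 36 (not isolated), via trimethylammonium iodide 37 (not isolated)
Conditions: LiN(SiMe3)2, THF, −78 °C; CH2=NMe2+ I−, −78 to 0 °C; then MeI, MeOH, rt; then aq. NaHCO3, CH2Cl2
Reagents that add atoms: N,N-dimethylmethyleneiminium iodide, C=[N+](C)C.[I-]; iodomethane, CI (its atoms are in 37 only)
Why: The lactone C11 methylene is the only acidic position; its enolate adds to the iminium salt (Mannich reaction), and quaternisation followed by base-induced elimination of trimethylamine gives the exocyclic methylene lactone, the classical end game for this unit.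

Step 26
Reactants: 38 α-methylene lactone of step 25
Product: 39 the 9α,10α-diol of 38 (acetonide removed; C1 and C8 silyl ethers kept)
Conditions: AcOH/THF/H2O (3:1:1), 40 °C
Reagents that add atoms: none
Why: Acid-catalysed hydrolysis of the isopropylidene acetal; hindered secondary silyl ethers survive buffered aqueous acetic acid, and the lactone and enyne are inert.

Step 27
Reactants: 39 9α,10α-diol of step 26
Product: 40 the 9α-acetate of 39 (10α-OH free)
Conditions: Ac2O, pyridine, DMAP (cat.), CH2Cl2, 0 °C to rt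
Reagents that add atoms: acetic anhydride, CC(=O)OC(C)=O
Why: Acylation distinguishes the secondary C9 hydroxyl from the tertiary C10 hydroxyl, which does not react under these conditions; C8 and C1 are still silylated, so the acetate can only go to C9.

Step 28
Reactants: 40 9α-acetate of step 27
Product: 41 the 1α,8α,10α-triol 9α-acetate (both silyl ethers removed)
Conditions: HF·pyridine, pyridine, THF, 0 °C to rt
Reagents that add atoms: none
Why: Buffered fluoride cleaves both silyl ethers; the acidic medium does not promote acetate migration or translactonisation to the C8 hydroxyl.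

Step 29
Reactants: 41 1α,8α,10α-triol 9α-acetate of step 28
Product: 42 the C1 ketone of 41 (conjugated ynone C1(=O)–C2≡C3–C4=C5; 8α-OH and 10α-OH free)
Conditions: MnO2, CH2Cl2, rt
Reagents that add atoms: none
Why: MnO2 oxidises only the propargylic C1 alcohol; the saturated C8 alcohol and the tertiary C10 alcohol are untouched, and the enynone has no γ-hydrogen at C4 and cannot isomerise to an allenone.

Step 30
Reactants: 42 ynone of step 29
Product: 43 (4Z,6R,7R,8S,9S,10S)-9-acetoxy-8-hydroxy-1-oxo-3,10-epoxygermacra-2,4,11(13)-trien-12,6-olide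
Conditions: Ph3PAuNTf2 (5 mol%), CH2Cl2, rt
Reagents that add atoms: none
Why: The cationic monovalent gold complex activates the alkyne and the tertiary C10 hydroxyl adds to C3 in a 5-endo-dig sense; protodeauration gives the 3(2H)-furanone, a standard cyclisation of α′-hydroxy ynones, and the acetylated C9 oxygen cannot compete.

Step 31
Reactants: 43 (4Z,6R,7R,8S,9S,10S)-9-acetoxy-8-hydroxy-1-oxo-3,10-epoxygermacra-2,4,11(13)-trien-12,6-olide
Product: 44 (4Z,6R,7S,8S,9S,10S)-9-acetoxy-8-(2-methylprop-2-enoyloxy)-1-oxo-3,10-epoxygermacra-2,4,11(13)-trien-12,6-olide (CNP0365569.2)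
Conditions: methacrylic anhydride, Et3N, DMAP (cat.), CH2Cl2, 0 °C
Reagents that add atoms: methacrylic anhydride, C=C(C)C(=O)OC(=O)C(C)=C
Why: Acyl transfer to the only remaining hydroxyl; excess anhydride at low temperature should esterify C8 faster than the neighbouring acetate can migrate or the lactone can shift to C8.

## Compound list

1 | but-3-en-1-ol | C=CCCO | starting material
2 | 1-[(but-3-en-1-yloxy)methyl]-4-methoxybenzene | C=CCCOCc1ccc(OC)cc1 | intermediate
3 | (E)-1,4-dibromobut-2-ene | BrC/C=C/CBr | starting material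
4 | 1-({[(3E)-5-bromopent-3-en-1-yl]oxy}methyl)-4-methoxybenzene | BrC/C=C/CCOCc1ccc(OC)cc1 | intermediate
5 | methacrolein | C=C(C)C=O | starting material
6 | vinylmagnesium bromide | C=C[Mg]Br | starting material
7 | rac-2-methylpenta-1,4-dien-3-ol | C=CC(O)C(C)=C | intermediate
8 | (S)-1-[(R)-2-methyloxiran-2-yl]prop-2-en-1-ol | C=C[C@H](O)[C@@]1(C)CO1 | intermediate
9 | (2R,3S)-2,3-dihydroxy-2-methylpent-4-en-1-yl benzoate | C=C[C@H](O)[C@](C)(O)COC(=O)c1ccccc1 | intermediate
10 | [(4R,5S)-5-ethenyl-2,2,4-trimethyl-1,3-dioxolan-4-yl]methyl benzoate | C=C[C@@H]1OC(C)(C)O[C@]1(C)COC(=O)c1ccccc1 | intermediate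
11 | [(4R,5R)-5-formyl-2,2,4-trimethyl-1,3-dioxolan-4-yl]methyl benzoate | O=C[C@@H]1OC(C)(C)O[C@]1(C)COC(=O)c1ccccc1 | intermediate
12 | [(4R,5S)-5-{(1S,2S)-1-hydroxy-2-[2-(4-methoxybenzyloxy)ethyl]but-3-en-1-yl}-2,2,4-trimethyl-1,3-dioxolan-4-yl]methyl benzoate | C=C[C@H](CCOCc1ccc(OC)cc1)[C@H](O)[C@@H]1OC(C)(C)O[C@]1(C)COC(=O)c1ccccc1 | intermediate
13 | [(4R,5S)-5-{(1S,2S)-1-(tert-butyldimethylsilyloxy)-2-[2-(4-methoxybenzyloxy)ethyl]but-3-en-1-yl}-2,2,4-trimethyl-1,3-dioxolan-4-yl]methyl benzoate | C=C[C@H](CCOCc1ccc(OC)cc1)[C@H](O[Si](C)(C)C(C)(C)C)[C@@H]1OC(C)(C)O[C@]1(C)COC(=O)c1ccccc1 | intermediate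
14 | [(4R,5S)-5-{(1S,2S)-1-(tert-butyldimethylsilyloxy)-2-[2-(4-methoxybenzyloxy)ethyl]but-3-en-1-yl}-2,2,4-trimethyl-1,3-dioxolan-4-yl]methanol | C=C[C@H](CCOCc1ccc(OC)cc1)[C@H](O[Si](C)(C)C(C)(C)C)[C@@H]1OC(C)(C)O[C@]1(C)CO | intermediate
15 | (4S,5S)-5-{(1S,2S)-1-(tert-butyldimethylsilyloxy)-2-[2-(4-methoxybenzyloxy)ethyl]but-3-en-1-yl}-2,2,4-trimethyl-1,3-dioxolane-4-carbaldehyde | C=C[C@H](CCOCc1ccc(OC)cc1)[C@H](O[Si](C)(C)C(C)(C)C)[C@@H]1OC(C)(C)O[C@]1(C)C=O | intermediate
16 | methyl propiolate | C#CC(=O)OC | starting material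
17 | methyl 2-(diisobutylalumanyl)prop-2-enoate | COC(=O)C(=C)[Al](CC(C)C)CC(C)C | intermediate (not isolated)
18 | methyl 2-{(R)-hydroxy[(4R,5S)-5-{(1S,2S)-1-(tert-butyldimethylsilyloxy)-2-[2-(4-methoxybenzyloxy)ethyl]but-3-en-1-yl}-2,2,4-trimethyl-1,3-dioxolan-4-yl]methyl}prop-2-enoate | C=C[C@H](CCOCc1ccc(OC)cc1)[C@H](O[Si](C)(C)C(C)(C)C)[C@@H]1OC(C)(C)O[C@]1(C)[C@H](O)C(=C)C(=O)OC | intermediate
19 | methyl 1α-hydroxy-9α,10α-(isopropylidenedioxy)-10β-methyl-7α-[2-(4-methoxybenzyloxy)ethyl]-8α-(tert-butyldimethylsilyloxy)cyclohept-2(6)-ene-2-carboxylate | COC(=O)C1=C[C@H](CCOCc2ccc(OC)cc2)[C@H](O[Si](C)(C)C(C)(C)C)[C@@H]2OC(C)(C)O[C@]2(C)[C@@H]1O | intermediate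
20 | methyl 1α,8α-bis(tert-butyldimethylsilyloxy)-9α,10α-(isopropylidenedioxy)-10β-methyl-7α-[2-(4-methoxybenzyloxy)ethyl]cyclohept-2(6)-ene-2-carboxylate | COC(=O)C1=C[C@H](CCOCc2ccc(OC)cc2)[C@H](O[Si](C)(C)C(C)(C)C)[C@@H]2OC(C)(C)O[C@]2(C)[C@@H]1O[Si](C)(C)C(C)(C)C | intermediate
21 | isopropenylmagnesium bromide | C=C(C)[Mg]Br | starting material
22 | N-methoxy-N-methylamide corresponding to ester 20 | CON(C)C(=O)C1=C[C@H](CCOCc2ccc(OC)cc2)[C@H](O[Si](C)(C)C(C)(C)C)[C@@H]2OC(C)(C)O[C@]2(C)[C@@H]1O[Si](C)(C)C(C)(C)C | intermediate (not isolated)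
23 | 1-[1α,8α-bis(tert-butyldimethylsilyloxy)-9α,10α-(isopropylidenedioxy)-10β-methyl-7α-[2-(4-methoxybenzyloxy)ethyl]cyclohept-2(6)-en-2-yl]-2-methylprop-2-en-1-one | C=C(C)C(=O)C1=C[C@H](CCOCc2ccc(OC)cc2)[C@H](O[Si](C)(C)C(C)(C)C)[C@@H]2OC(C)(C)O[C@]2(C)[C@@H]1O[Si](C)(C)C(C)(C)C | intermediate
24 | 1α,8α-bis(tert-butyldimethylsilyloxy)-9α,10α-(isopropylidenedioxy)-4α,10β-dimethyl-7α-[2-(4-methoxybenzyloxy)ethyl]bicyclo[5.3.0]dec-2(6)-en-3-one | O=C1[C@H](C)CC2=C1[C@@H](O[Si](C)(C)C(C)(C)C)[C@@](C)(OC(C)(C)O3)[C@@H]3[C@@H](O[Si](C)(C)C(C)(C)C)[C@H]2CCOCc1ccc(OC)cc1 | intermediate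
25 | 2β,6β-epoxy-1α,8α-bis(tert-butyldimethylsilyloxy)-9α,10α-(isopropylidenedioxy)-4α,10β-dimethyl-7α-[2-(4-methoxybenzyloxy)ethyl]bicyclo[5.3.0]decan-3-one | O=C1[C@H](C)C[C@@]23O[C@@]12[C@@H](O[Si](C)(C)C(C)(C)C)[C@@](C)(OC(C)(C)O4)[C@@H]4[C@@H](O[Si](C)(C)C(C)(C)C)[C@H]3CCOCc1ccc(OC)cc1 | intermediate (precursor of the key step)
26 | p-toluenesulfonylhydrazone of 25 at C3 | Cc1ccc(cc1)S(=O)(=O)NN=C1[C@H](C)C[C@@]23O[C@@]12[C@@H](O[Si](C)(C)C(C)(C)C)[C@@](C)(OC(C)(C)O4)[C@@H]4[C@@H](O[Si](C)(C)C(C)(C)C)[C@H]3CCOCc1ccc(OC)cc1 | intermediate (not isolated)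
27 | 1α,8α-bis(tert-butyldimethylsilyloxy)-9α,10α-(isopropylidenedioxy)-4α,10β-dimethyl-7α-[2-(4-methoxybenzyloxy)ethyl]cyclodec-2-yn-6-one | O=C1C[C@@H](C)C#C[C@@H](O[Si](C)(C)C(C)(C)C)[C@@](C)(OC(C)(C)O2)[C@@H]2[C@@H](O[Si](C)(C)C(C)(C)C)[C@H]1CCOCc1ccc(OC)cc1 | intermediate (product of the key step)
28 | trimethylsilyl enol ether of 27 (C5=C6, O-silylated at C6) | C[Si](C)(C)O/C1=C/[C@@H](C)C#C[C@@H](O[Si](C)(C)C(C)(C)C)[C@@](C)(OC(C)(C)O2)[C@@H]2[C@@H](O[Si](C)(C)C(C)(C)C)[C@H]1CCOCc1ccc(OC)cc1 | intermediate (not isolated)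
29 | (4Z)-1α,8α-bis(tert-butyldimethylsilyloxy)-9α,10α-(isopropylidenedioxy)-4,10β-dimethyl-7α-[2-(4-methoxybenzyloxy)ethyl]cyclodec-4-en-2-yn-6-one | O=C1/C=C(/C)C#C[C@@H](O[Si](C)(C)C(C)(C)C)[C@@](C)(OC(C)(C)O2)[C@@H]2[C@@H](O[Si](C)(C)C(C)(C)C)[C@H]1CCOCc1ccc(OC)cc1 | intermediate
30 | (4Z,6S)-6α-alcohol from 29 (hydroxyl cis to the C7 side chain) | O[C@H]1/C=C(/C)C#C[C@@H](O[Si](C)(C)C(C)(C)C)[C@@](C)(OC(C)(C)O2)[C@@H]2[C@@H](O[Si](C)(C)C(C)(C)C)[C@H]1CCOCc1ccc(OC)cc1 | intermediate
31 | (4Z,6R)-6β-yl 4-nitrobenzoate (C6 inverted; PMB ether kept) | O=C(O[C@@H]1/C=C(/C)C#C[C@@H](O[Si](C)(C)C(C)(C)C)[C@@](C)(OC(C)(C)O2)[C@@H]2[C@@H](O[Si](C)(C)C(C)(C)C)[C@H]1CCOCc1ccc(OC)cc1)c1ccc([N+](=O)[O-])cc1 | intermediate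
32 | (4Z,6R)-6β-yl 4-nitrobenzoate with free 2-hydroxyethyl side chain | O=C(O[C@@H]1/C=C(/C)C#C[C@@H](O[Si](C)(C)C(C)(C)C)[C@@](C)(OC(C)(C)O2)[C@@H]2[C@@H](O[Si](C)(C)C(C)(C)C)[C@H]1CCO)c1ccc([N+](=O)[O-])cc1 | intermediate
33 | (4Z,6R)-1α,8α-bis(tert-butyldimethylsilyloxy)-7α-(2-hydroxyethyl)-9α,10α-(isopropylidenedioxy)-4,10β-dimethylcyclodec-4-en-2-yn-6β-ol | O[C@@H]1/C=C(/C)C#C[C@@H](O[Si](C)(C)C(C)(C)C)[C@@](C)(OC(C)(C)O2)[C@@H]2[C@@H](O[Si](C)(C)C(C)(C)C)[C@H]1CCO | intermediate
34 | lactol (C12 hemiacetal closed onto the C6 oxygen; C12 epimers) | OC1C[C@H]2[C@H](O1)/C=C(/C)C#C[C@@H](O[Si](C)(C)C(C)(C)C)[C@@](C)(OC(C)(C)O3)[C@@H]3[C@H]2O[Si](C)(C)C(C)(C)C | intermediate (not isolated)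
35 | trans-fused 12,6-lactone: (4Z)-1α,8α-bis(tert-butyldimethylsilyloxy)-9α,10α-(isopropylidenedioxy)germacr-4-en-2-yn-12,6β-olide | O=C1C[C@H]2[C@H](O1)/C=C(/C)C#C[C@@H](O[Si](C)(C)C(C)(C)C)[C@@](C)(OC(C)(C)O3)[C@@H]3[C@H]2O[Si](C)(C)C(C)(C)C | intermediate
36 | 11-(dimethylaminomethyl) lactone (Mannich base; C11 epimers) | O=C1C(CN(C)C)[C@H]2[C@H](O1)/C=C(/C)C#C[C@@H](O[Si](C)(C)C(C)(C)C)[C@@](C)(OC(C)(C)O3)[C@@H]3[C@H]2O[Si](C)(C)C(C)(C)C | intermediate (not isolated)
37 | 11-(trimethylammoniomethyl) lactone iodide | O=C1C(C[N+](C)(C)C)[C@H]2[C@H](O1)/C=C(/C)C#C[C@@H](O[Si](C)(C)C(C)(C)C)[C@@](C)(OC(C)(C)O3)[C@@H]3[C@H]2O[Si](C)(C)C(C)(C)C.[I-] | intermediate (not isolated)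
38 | (4Z)-1α,8α-bis(tert-butyldimethylsilyloxy)-9α,10α-(isopropylidenedioxy)germacra-4,11(13)-dien-2-yn-12,6β-olide | O=C1C(=C)[C@H]2[C@H](O1)/C=C(/C)C#C[C@@H](O[Si](C)(C)C(C)(C)C)[C@@](C)(OC(C)(C)O3)[C@@H]3[C@H]2O[Si](C)(C)C(C)(C)C | intermediate
39 | (4Z)-1α,8α-bis(tert-butyldimethylsilyloxy)-9α,10α-dihydroxygermacra-4,11(13)-dien-2-yn-12,6β-olide | O=C1C(=C)[C@H]2[C@H](O1)/C=C(/C)C#C[C@@H](O[Si](C)(C)C(C)(C)C)[C@@](C)(O)[C@@H](O)[C@H]2O[Si](C)(C)C(C)(C)C | intermediate
40 | (4Z)-9α-acetoxy-1α,8α-bis(tert-butyldimethylsilyloxy)-10α-hydroxygermacra-4,11(13)-dien-2-yn-12,6β-olide | O=C1C(=C)[C@H]2[C@H](O1)/C=C(/C)C#C[C@@H](O[Si](C)(C)C(C)(C)C)[C@@](C)(O)[C@@H](OC(C)=O)[C@H]2O[Si](C)(C)C(C)(C)C | intermediate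
41 | (4Z)-9α-acetoxy-1α,8α,10α-trihydroxygermacra-4,11(13)-dien-2-yn-12,6β-olide | O=C1C(=C)[C@H]2[C@H](O1)/C=C(/C)C#C[C@@H](O)[C@@](C)(O)[C@@H](OC(C)=O)[C@H]2O | intermediate
42 | (4Z)-9α-acetoxy-8α,10α-dihydroxy-1-oxogermacra-4,11(13)-dien-2-yn-12,6β-olide | O=C1C(=C)[C@H]2[C@H](O1)/C=C(/C)C#CC(=O)[C@@](C)(O)[C@@H](OC(C)=O)[C@H]2O | intermediate
43 | (4Z,6R,7R,8S,9S,10S)-9-acetoxy-8-hydroxy-1-oxo-3,10-epoxygermacra-2,4,11(13)-trien-12,6-olide | O[C@H]1[C@H]2C(=C)C(=O)O[C@@H]2/C=C(/C)C2=CC(=O)[C@@](C)(O2)[C@H]1OC(C)=O | intermediate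
44 | (4Z,6R,7S,8S,9S,10S)-9-acetoxy-8-(2-methylprop-2-enoyloxy)-1-oxo-3,10-epoxygermacra-2,4,11(13)-trien-12,6-olide | C=C(C)C(=O)O[C@H]1[C@H]2C(=C)C(=O)O[C@@H]2/C=C(/C)C2=CC(=O)[C@@](C)(O2)[C@H]1OC(C)=O | target

## Step count and least certain steps

Total step count: 31. Longest linear sequence: 29 steps (steps 3–31, from methacrolein 5); bromide 4 is made in a two-step side branch (steps 1–2) and joins at step 8.

**Step 18 (key step).** Condensation at C3, which is flanked by the epoxide carbon and the C4 methine, may be slow. Acid-promoted opening of the epoxide, loss of the acetonide, or a hydrazone that ionises without cleaving the C2–C6 bond could then compete. The fallback sets out from 25 and returns at 27. The ketone is condensed under neutral conditions with 1-amino-trans-2,3-diphenylaziridine to give the N-aziridinyl imine F1, which is isolated and heated in toluene. Loss of trans-stilbene generates the same diazo-type intermediate without acid, and fragmentation with loss of N2 should give 27. This replaces the sulfinate leaving group and the acidic medium by a thermal, neutral process with an isolable intermediate.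

**Step 16 (Nazarov cyclisation).** The Lewis acid may strip the acetonide or a silyl ether, ionise the allylic C1 silyl ether, or allow a hydride shift from C1 to the oxyallyl cation before the proton at C6 is lost. The fallback sets out from 20 and returns at 24. The Weinreb amide 22 is isolated and treated with (E)-[1-methyl-2-(trimethylsilyl)vinyl]lithium to give the β-silyl dienone F2. FeCl3 in CH2Cl2 at −50 °C then effects a silicon-directed Nazarov cyclisation, in which the β-silyl group lowers the barrier and ends the cation by desilylation, giving the cis-fused 4-methylcyclopent-4-enone F3. DBU moves the double bond through the dienolates into the ring-fusion position to give 24.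

**Step 19 (dehydrogenation).** Enolisation may stray towards C7 and epimerise it, or the palladium may be held by the alkyne so that the enol ether is only hydrolysed back. The fallback sets out from 25 and returns at 29. In the epoxy ketone C4–H is the only enolisable position, so LiN(SiMe3)2/Me3SiCl gives the silyl enol ether F4 without any regiochemical choice, and Pd(OAc)2 gives the epoxy cyclopentenone F5 with the alkene already cis in the five-membered ring. Tosylhydrazide in AcOH/CH2Cl2 then converts F5 through its tosylhydrazone F6 into 29 directly. This moves the dehydrogenation ahead of the fragmentation at the price of a less closely precedented substrate for the key step.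

**Step 20 (C6 configuration).** Facial selectivity may be poor or reversed, because it rests on a conformational argument for a ten-membered ring, and the inversion in step 21 would then be unnecessary or harmful. The fallback sets out from 29 and returns at 33. A Corey–Bakshi–Shibata reduction with 2-methyl-CBS-oxazaborolidine (whichever enantiomer delivers the drawn configuration) and catecholborane, on the model that the enyne arm acts as the large group, is used to override the substrate bias and give the (6R)-alcohol F7 directly. DDQ then removes the PMB ether to give 33, and steps 21–23 are skipped.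

**Step 13 (ring-closing metathesis).** Closure onto a 2-substituted acrylate flanked by a quaternary centre may stall, with dimerisation through the vinyl group or alkene migration taking over. The fallback sets out from 15 and returns at 20. Vinylmagnesium bromide gives the C1 vinyl carbinol F8, whose two monosubstituted alkenes close easily to cycloheptenol F9. Dess–Martin oxidation gives cycloheptenone F10, I2/pyridine gives the 2-iodoenone F11, and Luche reduction gives the iodo allylic alcohol F12, which is silylated to F13. Methoxycarbonylation (Pd(PPh3)4, a zerovalent palladium catalyst, CO, MeOH, Et3N) then gives 20. The C1 configuration again does not matter.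

## Further compounds

F1 | step 18 | N-(trans-2,3-diphenylaziridin-1-yl)imine of 25 at C3 (aziridine from the racemic trans reagent) | c1ccccc1C1C(c2ccccc2)N1N=C1[C@H](C)C[C@@]23O[C@@]12[C@@H](O[Si](C)(C)C(C)(C)C)[C@@](C)(OC(C)(C)O4)[C@@H]4[C@@H](O[Si](C)(C)C(C)(C)C)[C@H]3CCOCc1ccc(OC)cc1
F2 | step 16 | (E)-2-methyl-3-(trimethylsilyl)prop-2-enoyl analogue of dienone 23 | C[Si](C)(C)/C=C(\C)C(=O)C1=C[C@H](CCOCc2ccc(OC)cc2)[C@H](O[Si](C)(C)C(C)(C)C)[C@@H]2OC(C)(C)O[C@]2(C)[C@@H]1O[Si](C)(C)C(C)(C)C
F3 | step 16 | cis-fused 4-methylbicyclo[5.3.0]dec-4-en-3-one isomer of 24 (H at C2 and C6 cis to each other, their face not defined) | O=C1C(C)=CC2C1[C@@H](O[Si](C)(C)C(C)(C)C)[C@@](C)(OC(C)(C)O3)[C@@H]3[C@@H](O[Si](C)(C)C(C)(C)C)[C@H]2CCOCc1ccc(OC)cc1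
F4 | step 19 | trimethylsilyl enol ether of 25 (C3=C4) | C[Si](C)(C)OC1=C(C)C[C@@]23O[C@@]12[C@@H](O[Si](C)(C)C(C)(C)C)[C@@](C)(OC(C)(C)O4)[C@@H]4[C@@H](O[Si](C)(C)C(C)(C)C)[C@H]3CCOCc1ccc(OC)cc1
F5 | step 19 | 2β,6β-epoxy-4-methylbicyclo[5.3.0]dec-4-en-3-one (C4=C5 dehydro derivative of 25) | O=C1C(C)=C[C@@]23O[C@@]12[C@@H](O[Si](C)(C)C(C)(C)C)[C@@](C)(OC(C)(C)O4)[C@@H]4[C@@H](O[Si](C)(C)C(C)(C)C)[C@H]3CCOCc1ccc(OC)cc1
F6 | step 19 | p-toluenesulfonylhydrazone of F5 | Cc1ccc(cc1)S(=O)(=O)NN=C1C(C)=C[C@@]23O[C@@]12[C@@H](O[Si](C)(C)C(C)(C)C)[C@@](C)(OC(C)(C)O4)[C@@H]4[C@@H](O[Si](C)(C)C(C)(C)C)[C@H]3CCOCc1ccc(OC)cc1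
F7 | step 20 | (4Z,6R)-6β-alcohol, C6 epimer of 30 (PMB ether kept) | O[C@@H]1/C=C(/C)C#C[C@@H](O[Si](C)(C)C(C)(C)C)[C@@](C)(OC(C)(C)O2)[C@@H]2[C@@H](O[Si](C)(C)C(C)(C)C)[C@H]1CCOCc1ccc(OC)cc1
F8 | step 13 | C1 vinyl carbinol from aldehyde 15 | C=C[C@H](CCOCc1ccc(OC)cc1)[C@H](O[Si](C)(C)C(C)(C)C)[C@@H]1OC(C)(C)O[C@]1(C)[C@H](O)C=C
F9 | step 13 | cyclohept-2(6)-en-1α-ol lacking the C2 ester (other groups as in 19) | C1=C[C@H](CCOCc2ccc(OC)cc2)[C@H](O[Si](C)(C)C(C)(C)C)[C@@H]2OC(C)(C)O[C@]2(C)[C@@H]1O
F10 | step 13 | corresponding cyclohept-2(6)-en-1-one | C1=C[C@H](CCOCc2ccc(OC)cc2)[C@H](O[Si](C)(C)C(C)(C)C)[C@@H]2OC(C)(C)O[C@]2(C)C1=O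
F11 | step 13 | 2-iodocyclohept-2(6)-en-1-one | IC1=C[C@H](CCOCc2ccc(OC)cc2)[C@H](O[Si](C)(C)C(C)(C)C)[C@@H]2OC(C)(C)O[C@]2(C)C1=O
F12 | step 13 | 2-iodocyclohept-2(6)-en-1α-ol | IC1=C[C@H](CCOCc2ccc(OC)cc2)[C@H](O[Si](C)(C)C(C)(C)C)[C@@H]2OC(C)(C)O[C@]2(C)[C@@H]1O
F13 | step 13 | 1α-tert-butyldimethylsilyl ether of F12 | IC1=C[C@H](CCOCc2ccc(OC)cc2)[C@H](O[Si](C)(C)C(C)(C)C)[C@@H]2OC(C)(C)O[C@]2(C)[C@@H]1O[Si](C)(C)C(C)(C)C
A1 | alternative 1 | open-chain C9 aldehyde bearing the 2-methyl-3-(triisopropylsilyloxy)furan, lactone and C8 methacrylate | C=C(C)C(=O)O[C@H](C=O)[C@H]1C(=C)C(=O)O[C@@H]1/C=C(/C)c1cc(O[Si](C(C)C)(C(C)C)C(C)C)c(C)o1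
A2 | alternative 1 | 9-deacetyl target (free C9 hydroxyl) | C=C(C)C(=O)O[C@H]1[C@H]2C(=C)C(=O)O[C@@H]2/C=C(/C)C2=CC(=O)[C@@](C)(O2)[C@H]1O
A3 | alternative 2 | cis-cyclooctenone with the C10 prop-1-ynyl ether, C8/C9 acetonide and silyl-protected C6 and side-chain oxygens | CC1(C)O[C@H]2[C@@H](C(=C)CO[Si](C)(C)C(C)(C)C)[C@H](O[Si](C)(C)C(C)(C)C)/C=C\C(=O)[C@@](C)(OC#CC)[C@H]2O1
A4 | alternative 2 | furanone-bridged ten-membered ring, seco-lactone protected | CC1(C)O[C@H]2[C@@H](C(=C)CO[Si](C)(C)C(C)(C)C)[C@H](O[Si](C)(C)C(C)(C)C)/C=C(/C)C3=CC(=O)[C@@](C)(O3)[C@H]2O1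
A5 | alternative 3 | open-chain enyne C8,C9-dialdehyde with lactone and C1/C10 acetonide | O=C[C@H]1C(=C)C(=O)O[C@@H]1/C=C(/C)C#C[C@@H]1OC(C)(C)O[C@@]1(C)C=O
A6 | alternative 3 | ten-membered enyne 8,9-diol | O[C@H]1[C@H]2C(=C)C(=O)O[C@@H]2/C=C(/C)C#C[C@@H]2OC(C)(C)O[C@@]2(C)[C@H]1O
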